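**Retrosynthetic overview**
1. Target 17, the (2S)-6-geranyl-5,7-dihydroxyflavanone with a 4-hydroxy-3,5-dimethoxyphenyl B ring, comes from its tris-MOM ether 16 by global acetal cleavage as the last step.
2. 16 is disconnected at O1–C8a and C4–C4a: aryllithium 14 opens the strained (S)-β-lactone 13 at the acyl carbon, and the released C2 alkoxide closes the pyranone ring by SNAr at C8a–F. Ring C is the only ring formed; rings A and B are bought as arenes.
3. Enabling feature: C8a is ortho to the C4 carbonyl and meta to O5 and O7, so a C8a–F bond is activated and not deactivated. O1–C2–C3–C4 maps onto the O–C4–C3–C2(=O) atoms of a 4-aryloxetan-2-one. Ring A (geranyl on C6 between O5 and O7, F para to C6) is mirror-symmetric, so the two lithiation sites are identical and 6- over 8-geranyl is fixed.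
4. Ring A piece 6 comes from 5-fluororesorcinol: C2 iodination, MOM protection, I/Mg exchange, Cu-catalysed geranylation.
5. Lactone 13 comes from acetosyringone: MOM protection, Claisen condensation, asymmetric transfer hydrogenation (sets C2), saponification, lactonisation with retention.

Key step: step 9

Remark: the SMILES is read as the (2S)-flavanone carrying an (E)-geranyl group at C6 between the 5- and 7-hydroxyls; this is the structure the route is planned to deliver.

**Route**

Step 1
Reactants: 1 5-fluororesorcinol
Product: 2 5-fluoro-2-iodobenzene-1,3-diol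
Conditions: I2, NaHCO3, H2O/THF, 0 °C
Reagents that add atoms: iodine, II
Why: Electrophilic aromatic iodination under bicarbonate buffering should go to C2, which is ortho to both hydroxyls and para to fluorine (the parent resorcinol gives 2-iodoresorcinol under these conditions), and this fixes the later geranyl site between the two oxygens.

Step 2
Reactants: 2 5-fluoro-2-iodobenzene-1,3-diol
Product: 3 5-fluoro-2-iodo-1,3-bis(methoxymethoxy)benzene
Conditions: NaH, MOMCl, DMF, 0 °C to rt
Reagents that add atoms: chloromethyl methyl ether, COCCl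
Why: Williamson-type O-alkylation of both phenoxides with MOMCl (acetal protection) gives ethers that survive the organometallic steps and later assist and stabilise the ortho-lithiation.

Step 3
Reactants: 3 5-fluoro-2-iodo-1,3-bis(methoxymethoxy)benzene; 4 geranyl bromide
Product: 6 5-fluoro-2-[(2E)-3,7-dimethylocta-2,6-dien-1-yl]-1,3-bis(methoxymethoxy)benzene, via aryl Grignard reagent 5 (not isolated)
Conditions: i-PrMgCl·LiCl, THF, 0 °C; then CuI (10 mol %), 4, −20 °C to rt
Reagents that add atoms: none
Why: Iodine–magnesium exchange places the aryl nucleophile exactly at the iodinated carbon, and copper-catalysed allylic substitution on geranyl bromide should occur at the primary α-carbon with retention of the (E)-alkene because attack of the 2,6-disubstituted aryl group at the tertiary γ-carbon is sterically blocked.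

Step 4
Reactants: 7 acetosyringone
Product: 8 1-[3,5-dimethoxy-4-(methoxymethoxy)phenyl]ethan-1-one
Conditions: MOMCl, K2CO3, acetone, 0 to 50 °C
Reagents that add atoms: chloromethyl methyl ether, COCCl
Why: O-alkylation of the acidic, carbonyl-conjugated phenol with MOMCl under carbonate base (acetal protection) masks the phenol for the enolate and organolithium chemistry that follows.

Step 5
Reactants: 8 1-[3,5-dimethoxy-4-(methoxymethoxy)phenyl]ethan-1-one
Product: 9 ethyl 3-[3,5-dimethoxy-4-(methoxymethoxy)phenyl]-3-oxopropanoate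
Conditions: NaH, (EtO)2CO, THF, reflux; AcOH quench
Reagents that add atoms: diethyl carbonate, CCOC(=O)OCC
Why: Crossed Claisen condensation of the methyl ketone enolate with diethyl carbonate is driven by irreversible deprotonation of the β-keto ester product.

Step 6
Reactants: 9 ethyl 3-[3,5-dimethoxy-4-(methoxymethoxy)phenyl]-3-oxopropanoate
Product: 10 ethyl (3S)-3-[3,5-dimethoxy-4-(methoxymethoxy)phenyl]-3-hydroxypropanoate
Conditions: RuCl[(S,S)-TsDPEN](p-cymene) (1 mol %), HCO2H/Et3N (5:2), EtOAc, rt
Reagents that add atoms: none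
Why: Noyori asymmetric transfer hydrogenation delivers hydride to one face of the aryl ketone through the CH–π-controlled six-membered transition state of the (S,S)-TsDPEN–Ru hydride, which by analogy with acetophenone should set the (S)-carbinol that becomes C2.

Step 7
Reactants: 10 ethyl (3S)-3-[3,5-dimethoxy-4-(methoxymethoxy)phenyl]-3-hydroxypropanoate
Product: 11 (3S)-3-[3,5-dimethoxy-4-(methoxymethoxy)phenyl]-3-hydroxypropanoic acid
Conditions: LiOH·H2O, THF/H2O, 0 °C to rt; 1 M HCl to pH 3 at 0 °C
Reagents that add atoms: lithium hydroxide, [Li+].[OH-]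
Why: Saponification of the ethyl ester at low temperature followed by cold, mild acidification should leave the benzylic carbinol stereocentre and the MOM ether untouched.

Step 8
Reactants: 11 (3S)-3-[3,5-dimethoxy-4-(methoxymethoxy)phenyl]-3-hydroxypropanoic acid
Product: 13 (4S)-4-[3,5-dimethoxy-4-(methoxymethoxy)phenyl]oxetan-2-one, via mixed carboxylic sulfonic anhydride 12 (not isolated)
Conditions: PhSO2Cl, pyridine, 0 to 4 °C
Reagents that add atoms: none
Why: Carboxyl-activating β-lactonisation with benzenesulfonyl chloride in pyridine proceeds by attack of the hydroxyl on the mixed anhydride, so the C–O bond of the stereocentre is not broken and the (S) configuration is retained.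

Step 9
Reactants: 6 5-fluoro-2-[(2E)-3,7-dimethylocta-2,6-dien-1-yl]-1,3-bis(methoxymethoxy)benzene; 13 (4S)-4-[3,5-dimethoxy-4-(methoxymethoxy)phenyl]oxetan-2-one
Product: 16 (2S)-2-[3,5-dimethoxy-4-(methoxymethoxy)phenyl]-6-[(2E)-3,7-dimethylocta-2,6-dien-1-yl]-5,7-bis(methoxymethoxy)chroman-4-one, via aryllithium 14 (not isolated), via lithium aldolate 15 (not isolated)
Conditions: 6, s-BuLi, THF, −78 °C; 13 in THF, −78 °C; DMPU, −78 to 0 °C, then rt; pH 7 buffer
Reagents that add atoms: none
Why: Proposed new method: the C–H flanked by F and OMOM in 6 (two identical sites) is lithiated, the hard aryllithium 14 adds to the strained lactone carbonyl of 13, and the tetrahedral intermediate collapses with acyl–O cleavage, releasing the strain of the oxetanone ring, to the lithium aldolate 15, whose alkoxide then displaces fluoride at C8a by addition–elimination to forge O1–C8a. The closest known reaction types are the acyl–oxygen opening of β-lactones by organolithium reagents to β-hydroxy ketones and the alkoxide SNAr closure of 2-fluoroaryl ketones to chroman-4-ones (tandem aldol–SNAr annulations), and only their union in one flask is untested. The pyranone ring closes in a 6-exo-trig addition to C8a through a Meisenheimer anion delocalised over C4a into the C4 carbonyl, and the closing ring itself holds that carbonyl in the arene plane. No stereocentre is created, since C2 is carried over from C4 of the lactone, whose C–O bond is never broken, so (S) in 13 becomes (2S) in 16. The step needs acyl over benzylic attack on the lactone (hard aryllithium at −78 °C), mono-addition (the chelated 2,6-disubstituted aryl ketone resists a second bulky aryllithium) and closure at C8a and not at C5 (fluoride is by far the better SNAr leaving group than OMOM, and O5 and O7 are meta to C8a and so do not deactivate it). Ring closure must also outrun retro-aldol cleavage of 15, which DMPU-assisted SNAr at or below 0 °C is expected to do.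

Step 10
Reactants: 16 (2S)-2-[3,5-dimethoxy-4-(methoxymethoxy)phenyl]-6-[(2E)-3,7-dimethylocta-2,6-dien-1-yl]-5,7-bis(methoxymethoxy)chroman-4-one
Product: 17 (2S)-6-[(2E)-3,7-dimethylocta-2,6-dien-1-yl]-5,7-dihydroxy-2-(4-hydroxy-3,5-dimethoxyphenyl)chroman-4-one
Conditions: HCl (1.25 M in MeOH), 0 °C to rt; solid NaHCO3 quench
Reagents that add atoms: none
Why: Acid-catalysed acetal exchange in methanol should remove all three MOM groups (the chelated 5-O-MOM fastest) under mild conditions of the kind used for prenylated and geranylated flavanones, so that neither the C2 configuration nor the acid-sensitive geranyl chain next to the free phenols should be affected.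

**Compound list**
1 | 5-fluororesorcinol (5-fluorobenzene-1,3-diol) | Oc1cc(O)cc(F)c1 | starting material
2 | 5-fluoro-2-iodobenzene-1,3-diol | Oc1cc(F)cc(O)c1I | intermediate
3 | 5-fluoro-2-iodo-1,3-bis(methoxymethoxy)benzene | COCOc1cc(F)cc(OCOC)c1I | intermediate
4 | geranyl bromide, (2E)-1-bromo-3,7-dimethylocta-2,6-diene | BrC/C=C(\C)CCC=C(C)C | starting material
5 | [4-fluoro-2,6-bis(methoxymethoxy)phenyl]magnesium chloride (LiCl complex, not isolated) | COCOc1cc(F)cc(OCOC)c1[Mg]Cl | intermediate
6 | 5-fluoro-2-[(2E)-3,7-dimethylocta-2,6-dien-1-yl]-1,3-bis(methoxymethoxy)benzene | COCOc1cc(F)cc(OCOC)c1C/C=C(\C)CCC=C(C)C | intermediate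
7 | acetosyringone, 1-(4-hydroxy-3,5-dimethoxyphenyl)ethan-1-one | CC(=O)c1cc(OC)c(O)c(OC)c1 | starting material
8 | 1-[3,5-dimethoxy-4-(methoxymethoxy)phenyl]ethan-1-one | CC(=O)c1cc(OC)c(OCOC)c(OC)c1 | intermediate
9 | ethyl 3-[3,5-dimethoxy-4-(methoxymethoxy)phenyl]-3-oxopropanoate | CCOC(=O)CC(=O)c1cc(OC)c(OCOC)c(OC)c1 | intermediate
10 | ethyl (3S)-3-[3,5-dimethoxy-4-(methoxymethoxy)phenyl]-3-hydroxypropanoate | CCOC(=O)C[C@H](O)c1cc(OC)c(OCOC)c(OC)c1 | intermediate
11 | (3S)-3-[3,5-dimethoxy-4-(methoxymethoxy)phenyl]-3-hydroxypropanoic acid | OC(=O)C[C@H](O)c1cc(OC)c(OCOC)c(OC)c1 | intermediate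
12 | mixed anhydride of acid 11 with benzenesulfonic acid, (S) at the carbinol (not isolated) | O=C(C[C@H](O)c1cc(OC)c(OCOC)c(OC)c1)OS(=O)(=O)c1ccccc1 | intermediate
13 | (4S)-4-[3,5-dimethoxy-4-(methoxymethoxy)phenyl]oxetan-2-one | COc1cc([C@@H]2CC(=O)O2)cc(OC)c1OCOC | intermediate
14 | {2-fluoro-5-[(2E)-3,7-dimethylocta-2,6-dien-1-yl]-4,6-bis(methoxymethoxy)phenyl}lithium (not isolated) | [Li]c1c(F)cc(OCOC)c(C/C=C(\C)CCC=C(C)C)c1OCOC | intermediate
15 | lithium (1S)-1-[3,5-dimethoxy-4-(methoxymethoxy)phenyl]-3-{2-fluoro-5-geranyl-4,6-bis(methoxymethoxy)phenyl}-3-oxopropan-1-olate (not isolated) | COc1cc([C@H](CC(=O)c2c(F)cc(OCOC)c(C/C=C(\C)CCC=C(C)C)c2OCOC)O[Li])cc(OC)c1OCOC | intermediate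
16 | (2S)-2-[3,5-dimethoxy-4-(methoxymethoxy)phenyl]-6-[(2E)-3,7-dimethylocta-2,6-dien-1-yl]-5,7-bis(methoxymethoxy)chroman-4-one | COc1cc([C@@H]2CC(=O)c3c(cc(OCOC)c(C/C=C(\C)CCC=C(C)C)c3OCOC)O2)cc(OC)c1OCOC | intermediate
17 | (2S)-6-[(2E)-3,7-dimethylocta-2,6-dien-1-yl]-5,7-dihydroxy-2-(4-hydroxy-3,5-dimethoxyphenyl)chroman-4-one (CNP0372687.1) | COc1cc([C@@H]2CC(=O)c3c(cc(O)c(C/C=C(\C)CCC=C(C)C)c3O)O2)cc(OC)c1O | target

**Summary**
Total step count: 10. Longest linear sequence: 7 steps (7 to 17 through steps 4–10); the ring A branch (steps 1–3) joins at step 9.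

**Steps most likely to fail**

Step 9 (Proposed new method). What may go wrong: on warming, retro-aldol or E1cB breakdown of the lithium aldolate may compete with a sluggish SNAr of the lithium alkoxide and erode the C2 configuration; over-addition to the ketone or enolisation of the lactone may lower conversion. The fallback uses known chemistry in separate operations; it sets out from 10 and comes back to the route at 16. Ester 10 is converted with MeNHOMe·HCl and i-PrMgCl (THF, −20 °C) into the Weinreb amide (3S)-3-[3,5-dimethoxy-4-(methoxymethoxy)phenyl]-3-hydroxy-N-methoxy-N-methylpropanamide F1. Silylation (TBSCl, imidazole, DMF) gives its tert-butyldimethylsilyl ether F2. F2 acylates aryllithium 14 (from 6 and s-BuLi, THF, −78 °C) to the (S)-β-silyloxy 2-fluoroaryl ketone F3, with the stable N-methoxy chelate preventing over-addition. Buffered desilylation (HF·pyridine, pyridine, THF, 0 °C) gives the free (S)-β-hydroxy 2-fluoroaryl ketone F4. A mild-base intramolecular SNAr etherification (Cs2CO3, DMF, 0 °C to rt) then closes O1–C8a to give 16.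

Step 8. What may go wrong: the β-aryl β-lactone may decarboxylate or oligomerise, and sulfonylation of the benzylic hydroxyl in place of the carboxylate would lead to elimination. The fallback drops the strained acyl donor; it sets out from 11 and comes back at 15. Acid 11 is condensed with 2,2-dimethoxypropane (PPTS cat., CH2Cl2, rt) to the unstrained cyclic acylal (6S)-6-[3,5-dimethoxy-4-(methoxymethoxy)phenyl]-2,2-dimethyl-1,3-dioxan-4-one F5. Addition of aryllithium 14 to its carbonyl at −78 °C, followed by loss of acetone from the ring-opened hemiketal alkoxide, should give the same lithium aldolate 15, which is carried on to 16 as in step 9.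

Step 1. What may go wrong: poor site selectivity of the iodination (attack at C4 next to fluorine) and over-iodination. The fallback replaces selective mono-halogenation by exhaustive bromination and selective reductive debromination; it sets out from 1 and comes back at 6. Compound 1 is brominated with 3 equivalents of Br2 (CHCl3, rt) to 2,4,6-tribromo-5-fluorobenzene-1,3-diol F6. Na2SO3 in aqueous NaOH/MeOH removes the two bromines para to a hydroxyl and should leave 2-bromo-5-fluorobenzene-1,3-diol F7. MOM protection (NaH, MOMCl, DMF) gives 2-bromo-5-fluoro-1,3-bis(methoxymethoxy)benzene F8. Bromine–lithium exchange (n-BuLi, THF, −78 °C) gives [4-fluoro-2,6-bis(methoxymethoxy)phenyl]lithium F9, which with CuI (cat.) and geranyl bromide 4 gives 6.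

**Further compounds**
F1 | step 9 | (3S)-3-[3,5-dimethoxy-4-(methoxymethoxy)phenyl]-3-hydroxy-N-methoxy-N-methylpropanamide | CON(C)C(=O)C[C@H](O)c1cc(OC)c(OCOC)c(OC)c1
F2 | step 9 | (3S)-3-(tert-butyldimethylsilyloxy)-3-[3,5-dimethoxy-4-(methoxymethoxy)phenyl]-N-methoxy-N-methylpropanamide | CON(C)C(=O)C[C@H](O[Si](C)(C)C(C)(C)C)c1cc(OC)c(OCOC)c(OC)c1
F3 | step 9 | (3S)-3-(tert-butyldimethylsilyloxy)-3-[3,5-dimethoxy-4-(methoxymethoxy)phenyl]-1-{2-fluoro-5-geranyl-4,6-bis(methoxymethoxy)phenyl}propan-1-one | COc1cc([C@H](CC(=O)c2c(F)cc(OCOC)c(C/C=C(\C)CCC=C(C)C)c2OCOC)O[Si](C)(C)C(C)(C)C)cc(OC)c1OCOC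
F4 | step 9 | (3S)-3-[3,5-dimethoxy-4-(methoxymethoxy)phenyl]-1-{2-fluoro-5-geranyl-4,6-bis(methoxymethoxy)phenyl}-3-hydroxypropan-1-one | COc1cc([C@H](CC(=O)c2c(F)cc(OCOC)c(C/C=C(\C)CCC=C(C)C)c2OCOC)O)cc(OC)c1OCOC
F5 | step 8 | (6S)-6-[3,5-dimethoxy-4-(methoxymethoxy)phenyl]-2,2-dimethyl-1,3-dioxan-4-one | COc1cc([C@@H]2CC(=O)OC(C)(C)O2)cc(OC)c1OCOC
F6 | step 1 | 2,4,6-tribromo-5-fluorobenzene-1,3-diol | Oc1c(Br)c(O)c(Br)c(F)c1Br
F7 | step 1 | 2-bromo-5-fluorobenzene-1,3-diol | Oc1cc(F)cc(O)c1Br
F8 | step 1 | 2-bromo-5-fluoro-1,3-bis(methoxymethoxy)benzene | COCOc1cc(F)cc(OCOC)c1Br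
F9 | step 1 | [4-fluoro-2,6-bis(methoxymethoxy)phenyl]lithium | [Li]c1c(OCOC)cc(F)cc1OCOC
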